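(The numbers in the tables are calculated from invented constants.)

**The ligand balance.** Write the balance of the incoming ligand first, even though the starting complex is the limiting reagent as charged. Gamma starts with both in the flask, beta feeds the starting complex, and eta feeds the ligand.

| flask | starting complex | incoming ligand | remark | time |
|---|---|---|---|---|
| larch | 0.010 M | 1.05 equiv | run made earlier |  |
| cedar | 0.010 M | 2.1 equiv | run made earlier |  |
| gamma | 0.010 M | 1.05 equiv | everything together at the start | 2.0 h |
| beta | 0.010 M (fed, over 80 min) | 1.05 equiv | all else is in the flask from the start; the feed brings no volume worth counting | 2.0 h |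
| eta | 0.010 M | 1.05 equiv (fed, over 80 min) | all else is in the flask from the start; the feed brings no volume worth counting | 2.0 h |

| run | time / min | complex with one exchanged / % | starting complex / % |
|---|---|---|---|
| larch | 4.00 | 5.8 | 95.7 |
| larch | 12.0 | 14.5 | 84.7 |
| larch | 20.0 | 21.7 | 77.5 |
| larch | 30.0 | 28.0 | 73.2 |
| larch | 40.0 | 33.5 | 66.8 |
| larch | 60.0 | 42.2 | 60.1 |
| larch | 80.0 | 43.0 | 55.3 |
| cedar | 5.00 | 12.4 | 84.6 |
| cedar | 10.0 | 23.0 | 78.6 |
| cedar | 15.0 | 28.0 | 70.2 |
| cedar | 20.0 | 35.0 | 62.6 |
| cedar | 25.0 | 38.6 | 61.0 |
| cedar | 30.0 | 43.9 | 56.0 |
| cedar | 40.0 | 49.7 | 49.1 |

(each reading ± 1 percentage point)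

1. which flask leads in amount of complex with one exchanged, in percent of the starting complex charged ("all alike" within 1.5 percentage points) (gamma / beta / eta / all alike)
2. how much complex with one exchanged is there at the end, in percent of the starting complex charged: gamma
3. how much complex with one exchanged is there at the end, in percent of the starting complex charged: beta
4. how much complex with one exchanged is there at the end, in percent of the starting complex charged: eta

- a reading or a percentage of complex with one exchanged counts all its forms, free or not

**Reading the ligand.** Each starting complex lost takes one ligand, so the slope of ln[starting complex] is k[incoming ligand]. The first cedar reading, with the ligand still near its charge, gives k of about 1.59 L mol⁻¹ min⁻¹. The cedar slope from 25.0 min to 40.0 min then reads [incoming ligand] as 0.00908 M. The balance, counting exchange, leaves 0.00742 M missing. The larch slope from 40.0 min to 80.0 min reads 0.00297 M, with 0.00364 M missing.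

**A second loss.** Per minute, cedar lost 3.76 times as much as larch on a doubled charge, so this loss looks second order in ligand. Cedar, with the larger signal, gives a loss constant of 1.20 L mol⁻¹ min⁻¹. Call the self-life the time in which the charged ligand halves by this loss with no complex acting: 79.6 min.

**My reckoning.** Beta's feed lasts about as long as that, and its early ligand meets little complex. Ligand left to itself for 2.0 h keeps 41.9% of the complex charge, and I take that as beta's figure, with eta above it.

**The forecast.** It gives 54% for gamma, 46% for beta and 46% for eta, so gamma leads: “Beta and eta come out nearly symmetric, so gamma leads”.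

**The flasks.** Gamma ends at 50.0%, beta at 35.0% and eta at 46.0%, so gamma leads.

    2 incoming ligand → self-condensation product (k = 0.562 L mol⁻¹ min⁻¹)
    complex with one exchanged + incoming ligand → leaving ligand + complex with two exchanged (k = 0.160 L mol⁻¹ min⁻¹)
    starting complex + incoming ligand → leaving ligand + complex with one exchanged (k = 1.43 L mol⁻¹ min⁻¹)
    crystals ⇌ complex with one exchanged, rate k4*(cs4 - [complex with one exchanged]) while solid is left; crystals form when [complex with one exchanged] > cs4 (solubility = 9.70 mM, k = 4.27 min⁻¹)

**What happened.** Over beta's first 80 min the mean [starting complex] was 0.00396 M, against 0.00700 M in gamma, and beta's self-condensation passed half of its turnover up to 2.0 h at 0.415 h, within the self-life of 84.7 min given by the scheme's constant. Exchange then ran on, and by 2.00 h beta's self-condensation product of 0.00232 M had taken 44.1% of the ligand charged. In a neighbour of beta charged with 2.60 equiv of incoming ligand, the self-life by the same constant shortens to 34.2 min. At the end that neighbour held 48.0% complex with one exchanged.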